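**The constants.** The constants set a race for second reagent, the limiting reagent, charged at 1.00 equiv, less than partner or third reagent.

    substrate + partner → intermediate A (k1 = 0.208 M⁻¹ s⁻¹)
    second reagent + intermediate A → intermediate B (k2 = 1.31 M⁻¹ s⁻¹)
    third reagent + intermediate B → target (k3 = 0.306 M⁻¹ s⁻¹)
    substrate + second reagent → side product (k4 = 0.00306 M⁻¹ s⁻¹)
    substrate ⇌ dormant form (K5 = 0.78, k5 = 0.0158 s⁻¹)
    second reagent + target → over-reaction product (k6 = 0.424 M⁻¹ s⁻¹)

all flasks: substrate 0.083 M; partner 1.20 equiv; second reagent 1.00 equiv
- Friday's: third reagent 1.80 equiv (fed, over 2.50 min); time 5.0 min; a stirred flask in which third reagent is dosed at a steady rate over 2.50 min without added volume, worked up at 5.0 min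
- Monday's: third reagent 1.80 equiv; a single well-mixed tank run continuously and read at steady state, 15.0 min in it on average
- Sunday's: third reagent 1.80 equiv; one stirred flow tank at steady state, fed with the mixture as stated, mean residence time 5.0 min
- Saturday's: third reagent 1.80 equiv; time 5.0 min; everything together in a closed stirred flask, run for 5.0 min

- the set-up with the highest amount of target at the outlet or at the end, in percent of the substrate put in ("none" if the first two lie within 2 percentage points) (Friday's / Monday's / Sunday's / Saturday's / none)
- amount of target at the outlet or at the end, in percent of the substrate put in, Friday's
- amount of target at the outlet or at the end, in percent of the substrate put in, Monday's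
- amount of target at the outlet or at the end, in percent of the substrate put in, Sunday's
- amount of target at the outlet or at the end, in percent of the substrate put in, Saturday's

- the stated concentrations are those of everything mixed, before any reaction; amounts are the same in each set-up
- the feed brings no volume worth counting
- run time (Friday's): 5.0 min

**The ledger.** Amounts here are shares of the substrate charge, and the flask followed is Saturday's. Each share reaching intermediate B takes one second reagent, and each over-reaction takes one more and removes a target. Consequently, in a flask whose second reagent has reached zero, target is one minus two times the share still waiting as substrate, dormant form or intermediate A, less any intermediate B and side product.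

**The upper bound.** Substrate and dormant form exchange in 27.7 s, less than the time the first step needs, so they are treated as one pool with a free share of 0.562. With partner in slight excess, that pool integrates to 17.4 % after 5.0 min. With second reagent at zero, the ledger ceiling, one minus two times this reckoned pool, is 65.1 %; it is an estimate, not a strict limit, because the pool is one. Every share of intermediate A lowers it by two, and the hand stops there. Third reagent stands in neither the first step nor the fifth, and the ceiling is carried unchanged to Friday's flask.

**The lower bound.** Over-reaction needs target and has a time of 28.4 s at the full second reagent charge. Take that time as the end of a stretch in which second reagent is assumed to be taken singly; the pool then reckons to 74.6 %. Assume further that what has passed reaches target and that each later passage is matched by one over-reaction, so that target stands still; this picture, which is no proof, gives a lower mark of 25.4 %.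

**The forecast.** The forecast gave 39 % for Friday's, 26.5 % for Monday's, 18.3 % for Sunday's and 35 % for Saturday's, named Friday's best, and warned that “the Friday-over-Saturday call is not secure”; its Saturday's figure lies inside the bracket.

**The result.** Friday's gives 35.9 %, Monday's 26.8 %, Sunday's 18.0 % and Saturday's 30.8 %, which puts Friday's first. Left until 50.0 min, Saturday's reads 31.5 %. Saturday's stands 34 percentage points under the ceiling. Friday's holds 13.8 % of intermediate A at the end, which, provided its second reagent reached zero, brings its ceiling down to 37.5 %, and left until 50.0 min, Friday's reads 36.7 %.

The rate constants are those of an exercise, and the outcome is calculated.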